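The α-methylene-γ-lactone is closed last, with CO2 as its carbonyl carbon (germacrane numbering). A glycidol-derived enal and an epoxy propargylic mesylate are joined by a Pd-catalysed allenylzinc addition (C6–C7), and the ten-membered ring is closed by an intramolecular Horner–Wadsworth–Emmons reaction (C1=C10). In the key step, macrocycle 24, an alkenylboronate at C11 with an inverted allylic chloride at C6, is carboxylated with CO2 under copper catalysis (C11–C12), and the carboxylate displaces the chloride in the same flask (O–C6). The step exploits the lactone ring O–C6–C7–C11–C12: C11 is a vinylic carbon that can carry a metal, and C6 is allylic to C4=C5, hence SN2-active.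

Key step: step 20

Remark on numbering: atoms are numbered as in germacranolides (ring C1–C10; C11, C12, C13 = lactone α-carbon, carbonyl carbon and exocyclic methylene; C14 on C10; C15 on C4). "1(10)E" is the CIP descriptor of the ring-cis C1=C10 bond (C2 and C9 on the same side). Acyclic intermediates 11 and 12 are named as nonane derivatives whose locants coincide with this numbering.

Remark on materials: (R)-glycidol, rac-pent-1-en-4-yn-3-ol and all reagents named are taken as commercial. IPr = 1,3-bis(2,6-diisopropylphenyl)imidazol-2-ylidene; dppp = 1,3-bis(diphenylphosphino)propane.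

Step 1
Reactants: 1 (R)-glycidol
Product: 2 (S)-pent-4-yne-1,2-diol
Conditions: lithium acetylide–ethylenediamine complex (3 equiv), DMSO, 0 → 23 °C
Reagents that add atoms: lithium acetylide–ethylenediamine complex, [Li+].[C-]#C.NCCN
Why: SN2 epoxide opening by the acetylide at the unsubstituted carbon leaves the carbinol centre (later C2) untouched, the descriptor changing from R to S only through the CIP priorities.

Step 2
Reactants: 2 (S)-pent-4-yne-1,2-diol
Product: 3 (S)-4,5-bis(triethylsilyloxy)pent-1-yne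
Conditions: TESCl, imidazole, DMF, 0 → 23 °C
Reagents that add atoms: chlorotriethylsilane, CC[Si](Cl)(CC)CC
Why: Standard silylation of both hydroxyls; the primary and the secondary TES ether are told apart later by a primary-selective Swern oxidation.

Step 3
Reactants: 3 (S)-4,5-bis(triethylsilyloxy)pent-1-yne
Product: 5 (S,E)-3-methyl-5,6-bis(triethylsilyloxy)hex-2-en-1-ol, via alkenyldimethylalane 4 (not isolated)
Conditions: AlMe3, Cp2ZrCl2 (20 mol%), CH2Cl2, 0 → 23 °C; then n-BuLi, −78 °C; (CH2O)n, THF, 23 °C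
Reagents that add atoms: trimethylaluminium, C[Al](C)C; paraformaldehyde (as formaldehyde), C=O
Why: Negishi carboalumination adds Me and Al syn across the alkyne (Me internal, Al terminal) and the alanate is hydroxymethylated with retention, which fixes the E geometry of C4=C5.

Step 4
Reactants: 5 (S,E)-3-methyl-5,6-bis(triethylsilyloxy)hex-2-en-1-ol
Product: 6 (S,E)-3-methyl-5,6-bis(triethylsilyloxy)hex-2-enal
Conditions: MnO2, CH2Cl2, 23 °C
Reagents that add atoms: none
Why: Chemoselective allylic oxidation with MnO2 gives the enal (C6 aldehyde) without touching the silyl ethers or the alkene geometry.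

Step 5
Reactants: 7 rac-pent-1-en-4-yn-3-ol
Product: 8 (S)-1-[(R)-oxiran-2-yl]prop-2-yn-1-ol
Conditions: Ti(OiPr)4 (10 mol%), L-(+)-diisopropyl tartrate (12 mol%), t-BuOOH (0.55 equiv), 4 Å molecular sieves, CH2Cl2, −20 °C
Reagents that add atoms: tert-butyl hydroperoxide, CC(C)(C)OO
Why: Sharpless kinetic resolution: the L-(+)-tartrate catalyst should epoxidise the (R)-alcohol faster and deliver oxygen to the face that gives the erythro epoxy alcohol, which sets C8 and leaves the (S)-alcohol behind.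

Step 6
Reactants: 8 (S)-1-[(R)-oxiran-2-yl]prop-2-yn-1-ol
Product: 9 (S)-1-[(R)-oxiran-2-yl]prop-2-yn-1-yl methanesulfonate
Conditions: MsCl, Et3N, CH2Cl2, −40 °C
Reagents that add atoms: methanesulfonyl chloride, CS(=O)(=O)Cl
Why: O-sulfonylation with retention gives the propargylic mesylate whose configuration encodes C7.

Step 7
Reactants: 6 (S,E)-3-methyl-5,6-bis(triethylsilyloxy)hex-2-enal; 9 (S)-1-[(R)-oxiran-2-yl]prop-2-yn-1-yl methanesulfonate
Product: 11 (2S,4E,6R,7S,8S)-8,9-epoxy-7-ethynyl-4-methyl-1,2-bis(triethylsilyloxy)non-4-en-6-ol, via allenylzinc 10 (not isolated)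
Conditions: Pd(OAc)2 (5 mol%), PPh3 (5 mol%), Et2Zn (3 equiv), THF, −78 → −20 °C
Reagents that add atoms: none
Why: Palladium-catalysed umpolung propargylation: zerovalent palladium displaces the mesylate anti (SN2′), Et2Zn takes over the allenyl group with retention and the allenylzinc adds to the enal by syn-SE2′ through a closed six-membered transition state, so C7 is set by net inversion at the mesylate carbon and C6 anti to it.

Step 8
Reactants: 11 (2S,4E,6R,7S,8S)-8,9-epoxy-7-ethynyl-4-methyl-1,2-bis(triethylsilyloxy)non-4-en-6-ol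
Product: 12 (2S,4E,6R,7S,8S)-8,9-epoxy-7-ethynyl-6-(4-methoxybenzyloxy)-4-methyl-1,2-bis(triethylsilyloxy)non-4-ene
Conditions: NaH, PMBCl, Bu4NI (cat.), THF/DMF, 0 °C
Reagents that add atoms: 4-methoxybenzyl chloride, COc1ccc(CCl)cc1
Why: Williamson etherification gives a C6 ether that is orthogonal to all silyl groups and is removed oxidatively just before C6 is activated.

Step 9
Reactants: 12 (2S,4E,6R,7S,8S)-8,9-epoxy-7-ethynyl-6-(4-methoxybenzyloxy)-4-methyl-1,2-bis(triethylsilyloxy)non-4-ene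
Product: 13 dimethyl [(5R)-5-[(1R,2R,3E,6S)-1-ethynyl-2-(4-methoxybenzyloxy)-4-methyl-6,7-bis(triethylsilyloxy)hept-3-en-1-yl]-2-oxotetrahydrofuran-3-yl]phosphonate (C10 epimers)
Conditions: (MeO)2P(O)CH2CO2Me (2 equiv), NaH (1.9 equiv), DME, 80 °C
Reagents that add atoms: trimethyl phosphonoacetate, COC(=O)CP(=O)(OC)OC
Why: The stabilised phosphonoacetate anion opens the epoxide at the terminal carbon (C9–C10 bond) and the C8 alkoxide lactonises onto the methyl ester (known route to α-phosphono-γ-butyrolactones); C8 is untouched and C10 is an inconsequential epimer mixture.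

Step 10
Reactants: 13 the α-phosphono lactone
Product: 14 dimethyl [(5R)-5-[(1R,2R,3E,6S)-1-ethynyl-2-(4-methoxybenzyloxy)-4-methyl-7-oxo-6-(triethylsilyloxy)hept-3-en-1-yl]-2-oxotetrahydrofuran-3-yl]phosphonate
Conditions: (COCl)2, DMSO, CH2Cl2, −78 → −40 °C; then Et3N, → 0 °C
Reagents that add atoms: none
Why: Swern oxidation converts a primary TES ether directly into the aldehyde (silyl exchange to the alkoxysulfonium salt, then elimination) while the more hindered secondary TES ether at C2 should stay.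

Step 11
Reactants: 14 the aldehyde phosphonate
Product: 15 (1(10)E,2S,4E,6R,7R,8R)-7-ethynyl-6-(4-methoxybenzyloxy)-4-methyl-2-(triethylsilyloxy)cyclodeca-1(10),4-diene-10,8-carbolactone
Conditions: LiCl, DBU, MeCN, slow addition at high dilution (about 1 mM), 23 °C
Reagents that add atoms: none
Why: Intramolecular Horner–Wadsworth–Emmons olefination under mild LiCl/amidine conditions closes the ten-membered ring at C1=C10; the α-phosphono lactone is expected to give the E-alkylidene lactone, which places C2 and C9 cis as the ring requires, and the α-silyloxy aldehyde should not epimerise.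

Step 12
Reactants: 15 the macrocyclic alkylidene lactone
Product: 16 (1(10)E,2S,4E,6R,7R,8R)-7-ethynyl-10-(hydroxymethyl)-6-(4-methoxybenzyloxy)-4-methyl-2-(triethylsilyloxy)cyclodeca-1(10),4-dien-8-ol
Conditions: DIBAL-H (5 equiv), CH2Cl2, −78 → 0 °C; Rochelle salt work-up
Reagents that add atoms: none
Why: 1,2-Reduction of the unsaturated lactone opens the bridge and releases the primary allylic C14 hydroxyl and the secondary C8 hydroxyl in one step.

Step 13
Reactants: 16 the diol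
Product: 17 (1(10)E,2S,4E,6R,7R,8R)-10-[(tert-butyldiphenylsilyloxy)methyl]-7-ethynyl-6-(4-methoxybenzyloxy)-4-methyl-2-(triethylsilyloxy)cyclodeca-1(10),4-dien-8-ol
Conditions: TBDPSCl, imidazole, CH2Cl2, 0 °C
Reagents that add atoms: tert-butyl(chloro)diphenylsilane, CC(C)(C)[Si](Cl)(c1ccccc1)c1ccccc1
Why: The bulky silyl chloride should select the primary allylic hydroxyl over the hindered secondary C8 hydroxyl.

Step 14
Reactants: 17 the C14 silyl ether
Product: 19 (1(10)E,2S,4E,6R,7R,8R)-10-[(tert-butyldiphenylsilyloxy)methyl]-6-(4-methoxybenzyloxy)-4-methyl-7-[1-(4,4,5,5-tetramethyl-1,3,2-dioxaborolan-2-yl)vinyl]-2-(triethylsilyloxy)cyclodeca-1(10),4-dien-8-ol, via alkenylalane 18 (not isolated)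
Conditions: Ni(dppp)Cl2 (5 mol%), DIBAL-H (2.5 equiv), THF, 0 → 23 °C; then MeOBpin (3 equiv), 23 → 70 °C
Reagents that add atoms: 2-methoxy-4,4,5,5-tetramethyl-1,3,2-dioxaborolane, COB1OC(C)(C)C(C)(C)O1
Why: Nickel-catalysed Markovnikov hydroalumination places aluminium on the internal alkyne carbon (C11) and Al-to-B exchange with MeOBpin gives the 1,1-disubstituted alkenylboronate; the step is placed before any ester is present and the C8 hydroxyl is carried as its aluminium alkoxide.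

Step 15
Reactants: 19 the alkenylboronate alcohol
Product: 20 (1(10)E,2S,4E,6R,7R,8R)-10-[(tert-butyldiphenylsilyloxy)methyl]-6-(4-methoxybenzyloxy)-4-methyl-7-[1-(4,4,5,5-tetramethyl-1,3,2-dioxaborolan-2-yl)vinyl]-2-(triethylsilyloxy)cyclodeca-1(10),4-dien-8-yl methacrylate
Conditions: methacrylic anhydride, Et3N, DMAP, CH2Cl2, 23 °C
Reagents that add atoms: methacrylic anhydride, C=C(C)C(=O)OC(=O)C(C)=C
Why: DMAP-catalysed acylation of the only free hydroxyl installs the C8 methacrylate with retention.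

Step 16
Reactants: 20 the C8 methacrylate
Product: 21 (1(10)E,2S,4E,6R,7R,8R)-10-[(tert-butyldiphenylsilyloxy)methyl]-2-hydroxy-6-(4-methoxybenzyloxy)-4-methyl-7-[1-(4,4,5,5-tetramethyl-1,3,2-dioxaborolan-2-yl)vinyl]cyclodeca-1(10),4-dien-8-yl methacrylate
Conditions: PPTS (cat.), MeOH/CH2Cl2, 0 °C
Reagents that add atoms: none
Why: Mild acid methanolysis removes the TES ether well before the TBDPS ether, the PMB ether or the pinacol boronate are affected.

Step 17
Reactants: 21 the C2 alcohol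
Product: 22 (1(10)E,2S,4E,6R,7R,8R)-2-acetoxy-10-[(tert-butyldiphenylsilyloxy)methyl]-6-(4-methoxybenzyloxy)-4-methyl-7-[1-(4,4,5,5-tetramethyl-1,3,2-dioxaborolan-2-yl)vinyl]cyclodeca-1(10),4-dien-8-yl methacrylate
Conditions: Ac2O, pyridine, DMAP (cat.), CH2Cl2, 0 °C
Reagents that add atoms: acetic anhydride, CC(=O)OC(C)=O
Why: Standard acetylation of the C2 hydroxyl with retention.

Step 18
Reactants: 22 the C2 acetate
Product: 23 (1(10)E,2S,4E,6R,7S,8R)-2-acetoxy-10-[(tert-butyldiphenylsilyloxy)methyl]-6-hydroxy-4-methyl-7-[1-(4,4,5,5-tetramethyl-1,3,2-dioxaborolan-2-yl)vinyl]cyclodeca-1(10),4-dien-8-yl methacrylate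
Conditions: DDQ (1.2 equiv), CH2Cl2/pH 7 buffer, 0 °C
Reagents that add atoms: none
Why: Oxidative cleavage of the PMB ether frees the C6 hydroxyl under neutral conditions that suppress 1,3-acyl migration from O8, with no change at C6 (the C7 descriptor changes only through CIP priorities); 23 is used at once.

Step 19
Reactants: 23 the C6 allylic alcohol
Product: 24 (1(10)E,2S,4E,6S,7R,8R)-2-acetoxy-10-[(tert-butyldiphenylsilyloxy)methyl]-6-chloro-4-methyl-7-[1-(4,4,5,5-tetramethyl-1,3,2-dioxaborolan-2-yl)vinyl]cyclodeca-1(10),4-dien-8-yl methacrylate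
Conditions: PPh3, hexachloroacetone, CH2Cl2, −20 → 0 °C
Reagents that add atoms: hexachloroacetone, O=C(C(Cl)(Cl)Cl)C(Cl)(Cl)Cl
Why: Appel-type chlorination: chloride displaces the alkoxyphosphonium group at C6 by SN2 with inversion (6R to 6S), under conditions chosen because they keep allylic transposition of secondary allylic alcohols low.

Step 20
Reactants: 24 the allylic chloride alkenylboronate
Product: 26 (1(10)E,2S,4E,6R,7R,8R)-2-acetoxy-14-(tert-butyldiphenylsilyloxy)-8-(methacryloyloxy)germacra-1(10),4,11(13)-trien-12,6-olide, via caesium carboxylate 25 (not isolated)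
Conditions: (IPr)CuCl (10 mol%), CsF (3 equiv), CO2 (1 atm), DMF, 70 °C
Reagents that add atoms: carbon dioxide, O=C=O
Why: CsF converts the alkenylboronate into a fluoroborate that transmetalates to copper at C11, CO2 inserts into the Cu–C(sp2) bond to form C11–C12, and the caesium acrylate 25 then attacks C6 from the side opposite to chloride to form O–C6. The closest known reaction types are the copper-catalysed carboxylation of alkenylboronic esters with CO2 and the caesium-carboxylate SN2 esterification of secondary halides in DMF, here run as a domino in one flask. The γ-lactone closes in the 5-exo-tet mode. The only new stereocentre, C6, is set by stereospecific inversion of the (6S)-chloride, which gives the 6R, trans-fused lactone, while C7 and C8 are not touched. The step needs SN2 at C6 to win over SN2′ at C4 and over elimination, which the five- versus seven-membered ring size and the allylic activation of C6 should secure. It also needs the carboxylate to form before the chloride is lost, which the weakly basic fluoride medium under CO2 favours; any loss of the silyl ether only anticipates step 21.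

Step 21
Reactants: 26 the silyl-protected lactone
Product: 27 (1(10)E,2S,4E,6R,7R,8R)-2-acetoxy-14-hydroxy-8-(methacryloyloxy)germacra-1(10),4,11(13)-trien-12,6-olide (CNP0138477.2)
Conditions: HF·pyridine, pyridine, THF, 0 → 23 °C
Reagents that add atoms: none
Why: Buffered fluoride desilylation frees the C14 hydroxyl without touching the acetate, the methacrylate or the α-methylene lactone.

Compound list
1 | (R)-glycidol | OC[C@@H]1CO1 | starting material
2 | (S)-pent-4-yne-1,2-diol | OC[C@@H](O)CC#C | intermediate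
3 | (S)-4,5-bis(triethylsilyloxy)pent-1-yne | CC[Si](CC)(CC)OC[C@@H](O[Si](CC)(CC)CC)CC#C | intermediate
4 | (S,E)-[2-methyl-4,5-bis(triethylsilyloxy)pent-1-en-1-yl]dimethylalane | CC[Si](CC)(CC)OC[C@@H](O[Si](CC)(CC)CC)C/C(C)=C/[Al](C)C | intermediate (not isolated)
5 | (S,E)-3-methyl-5,6-bis(triethylsilyloxy)hex-2-en-1-ol | CC[Si](CC)(CC)OC[C@@H](O[Si](CC)(CC)CC)C/C(C)=C/CO | intermediate
6 | (S,E)-3-methyl-5,6-bis(triethylsilyloxy)hex-2-enal | CC[Si](CC)(CC)OC[C@@H](O[Si](CC)(CC)CC)C/C(C)=C/C=O | intermediate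
7 | rac-pent-1-en-4-yn-3-ol | C#CC(O)C=C | starting material
8 | (S)-1-[(R)-oxiran-2-yl]prop-2-yn-1-ol | C#C[C@H](O)[C@H]1CO1 | intermediate
9 | (S)-1-[(R)-oxiran-2-yl]prop-2-yn-1-yl methanesulfonate | C#C[C@H](OS(C)(=O)=O)[C@H]1CO1 | intermediate
10 | ethyl{3-[(S)-oxiran-2-yl]propa-1,2-dien-1-yl}zinc, allene axis set by anti SN2′ displacement | CC[Zn]C([H])=[C@@]=C([H])[C@H]1CO1 | intermediate (not isolated)
11 | (2S,4E,6R,7S,8S)-8,9-epoxy-7-ethynyl-4-methyl-1,2-bis(triethylsilyloxy)non-4-en-6-ol | CC[Si](CC)(CC)OC[C@@H](O[Si](CC)(CC)CC)C/C(C)=C/[C@@H](O)[C@H](C#C)[C@H]1CO1 | intermediate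
12 | (2S,4E,6R,7S,8S)-8,9-epoxy-7-ethynyl-6-(4-methoxybenzyloxy)-4-methyl-1,2-bis(triethylsilyloxy)non-4-ene | CC[Si](CC)(CC)OC[C@@H](O[Si](CC)(CC)CC)C/C(C)=C/[C@@H](OCc1ccc(OC)cc1)[C@H](C#C)[C@H]1CO1 | intermediate
13 | dimethyl [(5R)-5-[(1R,2R,3E,6S)-1-ethynyl-2-(4-methoxybenzyloxy)-4-methyl-6,7-bis(triethylsilyloxy)hept-3-en-1-yl]-2-oxotetrahydrofuran-3-yl]phosphonate (C10 epimers) | CC[Si](CC)(CC)OC[C@@H](O[Si](CC)(CC)CC)C/C(C)=C/[C@@H](OCc1ccc(OC)cc1)[C@H](C#C)[C@H]1CC(P(=O)(OC)OC)C(=O)O1 | intermediate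
14 | dimethyl [(5R)-5-[(1R,2R,3E,6S)-1-ethynyl-2-(4-methoxybenzyloxy)-4-methyl-7-oxo-6-(triethylsilyloxy)hept-3-en-1-yl]-2-oxotetrahydrofuran-3-yl]phosphonate | O=C[C@@H](O[Si](CC)(CC)CC)C/C(C)=C/[C@@H](OCc1ccc(OC)cc1)[C@H](C#C)[C@H]1CC(P(=O)(OC)OC)C(=O)O1 | intermediate
15 | (1(10)E,2S,4E,6R,7R,8R)-7-ethynyl-6-(4-methoxybenzyloxy)-4-methyl-2-(triethylsilyloxy)cyclodeca-1(10),4-diene-10,8-carbolactone (C14 carbonyl on C10, lactone oxygen on C8) | O=C1O[C@@H]2C/C1=C\[C@@H](O[Si](CC)(CC)CC)C/C(C)=C/[C@@H](OCc1ccc(OC)cc1)[C@@H]2C#C | intermediate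
16 | (1(10)E,2S,4E,6R,7R,8R)-7-ethynyl-10-(hydroxymethyl)-6-(4-methoxybenzyloxy)-4-methyl-2-(triethylsilyloxy)cyclodeca-1(10),4-dien-8-ol | O[C@@H]1C/C(CO)=C\[C@@H](O[Si](CC)(CC)CC)C/C(C)=C/[C@@H](OCc2ccc(OC)cc2)[C@@H]1C#C | intermediate
17 | (1(10)E,2S,4E,6R,7R,8R)-10-[(tert-butyldiphenylsilyloxy)methyl]-7-ethynyl-6-(4-methoxybenzyloxy)-4-methyl-2-(triethylsilyloxy)cyclodeca-1(10),4-dien-8-ol | O[C@@H]1C/C(CO[Si](c2ccccc2)(c2ccccc2)C(C)(C)C)=C\[C@@H](O[Si](CC)(CC)CC)C/C(C)=C/[C@@H](OCc2ccc(OC)cc2)[C@@H]1C#C | intermediate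
18 | C11 alkenyl(diisobutyl)alane of 17 with the C8 oxygen as diisobutylaluminium alkoxide | CC(C)C[Al](CC(C)C)O[C@@H]1C/C(CO[Si](c2ccccc2)(c2ccccc2)C(C)(C)C)=C\[C@@H](O[Si](CC)(CC)CC)C/C(C)=C/[C@@H](OCc2ccc(OC)cc2)[C@@H]1C(=C)[Al](CC(C)C)CC(C)C | intermediate (not isolated)
19 | (1(10)E,2S,4E,6R,7R,8R)-10-[(tert-butyldiphenylsilyloxy)methyl]-6-(4-methoxybenzyloxy)-4-methyl-7-[1-(4,4,5,5-tetramethyl-1,3,2-dioxaborolan-2-yl)vinyl]-2-(triethylsilyloxy)cyclodeca-1(10),4-dien-8-ol | O[C@@H]1C/C(CO[Si](c2ccccc2)(c2ccccc2)C(C)(C)C)=C\[C@@H](O[Si](CC)(CC)CC)C/C(C)=C/[C@@H](OCc2ccc(OC)cc2)[C@@H]1C(=C)B1OC(C)(C)C(C)(C)O1 | intermediate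
20 | C8 methacrylate of 19 (1(10)E,2S,4E,6R,7R,8R) | C=C(C)C(=O)O[C@@H]1C/C(CO[Si](c2ccccc2)(c2ccccc2)C(C)(C)C)=C\[C@@H](O[Si](CC)(CC)CC)C/C(C)=C/[C@@H](OCc2ccc(OC)cc2)[C@@H]1C(=C)B1OC(C)(C)C(C)(C)O1 | intermediate
21 | C2 alcohol: 20 without the triethylsilyl group (1(10)E,2S,4E,6R,7R,8R) | C=C(C)C(=O)O[C@@H]1C/C(CO[Si](c2ccccc2)(c2ccccc2)C(C)(C)C)=C\[C@@H](O)C/C(C)=C/[C@@H](OCc2ccc(OC)cc2)[C@@H]1C(=C)B1OC(C)(C)C(C)(C)O1 | intermediate
22 | C2 acetate of 21 (1(10)E,2S,4E,6R,7R,8R) | C=C(C)C(=O)O[C@@H]1C/C(CO[Si](c2ccccc2)(c2ccccc2)C(C)(C)C)=C\[C@@H](OC(C)=O)C/C(C)=C/[C@@H](OCc2ccc(OC)cc2)[C@@H]1C(=C)B1OC(C)(C)C(C)(C)O1 | intermediate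
23 | (1(10)E,2S,4E,6R,7S,8R)-2-acetoxy-10-[(tert-butyldiphenylsilyloxy)methyl]-6-hydroxy-4-methyl-7-[1-(4,4,5,5-tetramethyl-1,3,2-dioxaborolan-2-yl)vinyl]cyclodeca-1(10),4-dien-8-yl methacrylate | C=C(C)C(=O)O[C@@H]1C/C(CO[Si](c2ccccc2)(c2ccccc2)C(C)(C)C)=C\[C@@H](OC(C)=O)C/C(C)=C/[C@@H](O)[C@@H]1C(=C)B1OC(C)(C)C(C)(C)O1 | intermediate
24 | (1(10)E,2S,4E,6S,7R,8R)-2-acetoxy-10-[(tert-butyldiphenylsilyloxy)methyl]-6-chloro-4-methyl-7-[1-(4,4,5,5-tetramethyl-1,3,2-dioxaborolan-2-yl)vinyl]cyclodeca-1(10),4-dien-8-yl methacrylate | C=C(C)C(=O)O[C@@H]1C/C(CO[Si](c2ccccc2)(c2ccccc2)C(C)(C)C)=C\[C@@H](OC(C)=O)C/C(C)=C/[C@H](Cl)[C@@H]1C(=C)B1OC(C)(C)C(C)(C)O1 | intermediate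
25 | caesium 2-[(1(10)E,2S,4E,6S,7R,8R)-macrocyclyl]acrylate: 24 with CO2Cs in place of the boronate | C=C(C)C(=O)O[C@@H]1C/C(CO[Si](c2ccccc2)(c2ccccc2)C(C)(C)C)=C\[C@@H](OC(C)=O)C/C(C)=C/[C@H](Cl)[C@@H]1C(=C)C(=O)[O-].[Cs+] | intermediate (not isolated)
26 | (1(10)E,2S,4E,6R,7R,8R)-2-acetoxy-14-(tert-butyldiphenylsilyloxy)-8-(methacryloyloxy)germacra-1(10),4,11(13)-trien-12,6-olide | C=C(C)C(=O)O[C@@H]1C/C(CO[Si](c2ccccc2)(c2ccccc2)C(C)(C)C)=C\[C@@H](OC(C)=O)C/C(C)=C/[C@H]2OC(=O)C(=C)[C@@H]21 | intermediate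
27 | (1(10)E,2S,4E,6R,7R,8R)-2-acetoxy-14-hydroxy-8-(methacryloyloxy)germacra-1(10),4,11(13)-trien-12,6-olide (CNP0138477.2) | C=C(C)C(=O)O[C@@H]1C/C(CO)=C\[C@@H](OC(C)=O)C/C(C)=C/[C@H]2OC(=O)C(=C)[C@@H]21 | target

Total step count: 21. Longest linear sequence: 19 steps (steps 1–4 and 7–21; steps 5–6 make the second fragment).

Steps most likely to fail

Step 20 (key step). What may go wrong: fluoride-induced elimination or substitution at the allylic chloride, or protodeboronation, before CO2 is captured, so that carboxylation and ring closure do not follow one another. The fallback keeps both bonds in one operation but changes the closure from direct SN2 to a π-allyl substitution with net retention; it sets out from alcohol 23 (step 19 is then not needed) and returns at 26. Acylation of 23 with methyl chloroformate and pyridine would give the C6 methyl carbonate F1. Copper-catalysed carboxylation of F1 ((IPr)CuCl, CsF, CO2, DMF, 60 °C) would give the caesium carboxylate F2, which is not isolated. Addition of Pd(PPh3)4 to the same flask at 23 °C should ionise the allylic carbonate anti (much faster than the C2 acetate) and let the carboxylate attack C6 of the π-allyl complex anti to palladium (Tsuji–Trost lactonisation, 5-exo, double inversion), giving 26.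

Step 11. What may go wrong: intermolecular olefination (oligomerisation) outrunning closure of the bridged ten-membered ring, or erosion of the E selectivity under the strain of the bicycle. The fallback closes a flexible monocycle without the lactone bridge and creates the C8/C14 oxygen pattern afterwards; it sets out from 13 and returns at 16. Aminolysis of lactone 13 with Me(MeO)NH·HCl and AlMe3 would give the open-chain hydroxy Weinreb amide F3. Acetylation (Ac2O, pyridine) would give the C8 acetate F4, and Swern oxidation of its primary TES ether the aldehyde F5. Horner–Wadsworth–Emmons closure (LiCl, iPr2NEt, MeCN, high dilution) would give the monocyclic E-configured unsaturated Weinreb amide F6. DIBAL-H at −78 °C should reduce the amide to the aldehyde and cleave the acetate to give the hydroxy enal F7, and Luche reduction (NaBH4, CeCl3) would give diol 16.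

Step 19. What may go wrong: loss of positional and stereochemical integrity at the hindered allylic oxyphosphonium salt (SN2′ transposition to C4, ionisation with partial retention, or elimination to a diene). The fallback separates inversion from activation; it sets out from 23 and returns at 26. Mitsunobu reaction of 23 with formic acid (PPh3, DIAD, toluene, 0 °C) would give the inverted (6S)-formate F8. KHCO3 in MeOH at 0 °C should remove the formate selectively and give the (6S)-alcohol F9. Ms2O and Et3N at −20 °C would give, with retention, the (6S)-mesylate F10, used crude. Under the conditions of step 20 at lower temperature F10 should give the caesium carboxylate F11, not isolated, which closes to 26 by the same SN2 displacement.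

Further compounds
F1 | step 20 | C6 methyl carbonate of 23 (1(10)E,2S,4E,6R,7R,8R) | C=C(C)C(=O)O[C@@H]1C/C(CO[Si](c2ccccc2)(c2ccccc2)C(C)(C)C)=C\[C@@H](OC(C)=O)C/C(C)=C/[C@@H](OC(=O)OC)[C@@H]1C(=C)B1OC(C)(C)C(C)(C)O1
F2 | step 20 | caesium acrylate from F1 (CO2Cs in place of the boronate; not isolated) | C=C(C)C(=O)O[C@@H]1C/C(CO[Si](c2ccccc2)(c2ccccc2)C(C)(C)C)=C\[C@@H](OC(C)=O)C/C(C)=C/[C@@H](OC(=O)OC)[C@@H]1C(=C)C(=O)[O-].[Cs+]
F3 | step 11 | open-chain hydroxy Weinreb amide from 13 (2S,4E,6R,7R,8R; C8 hydroxyl, C10 phosphonate, C14 N-methoxy-N-methylamide) | CC[Si](CC)(CC)OC[C@@H](O[Si](CC)(CC)CC)C/C(C)=C/[C@@H](OCc1ccc(OC)cc1)[C@H](C#C)[C@H](O)CC(P(=O)(OC)OC)C(=O)N(C)OC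
F4 | step 11 | C8 acetate of F3 | CC[Si](CC)(CC)OC[C@@H](O[Si](CC)(CC)CC)C/C(C)=C/[C@@H](OCc1ccc(OC)cc1)[C@H](C#C)[C@H](OC(C)=O)CC(P(=O)(OC)OC)C(=O)N(C)OC
F5 | step 11 | C1 aldehyde of F4 | O=C[C@@H](O[Si](CC)(CC)CC)C/C(C)=C/[C@@H](OCc1ccc(OC)cc1)[C@H](C#C)[C@H](OC(C)=O)CC(P(=O)(OC)OC)C(=O)N(C)OC
F6 | step 11 | (1(10)E,2S,4E,6R,7R,8R)-8-acetoxy-7-ethynyl-N-methoxy-6-(4-methoxybenzyloxy)-N,4-dimethyl-2-(triethylsilyloxy)cyclodeca-1(10),4-diene-10-carboxamide | CC(=O)O[C@@H]1C/C(C(=O)N(C)OC)=C\[C@@H](O[Si](CC)(CC)CC)C/C(C)=C/[C@@H](OCc2ccc(OC)cc2)[C@@H]1C#C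
F7 | step 11 | (1(10)E,2S,4E,6R,7R,8R)-7-ethynyl-8-hydroxy-6-(4-methoxybenzyloxy)-4-methyl-2-(triethylsilyloxy)cyclodeca-1(10),4-diene-10-carbaldehyde | O[C@@H]1C/C(C=O)=C\[C@@H](O[Si](CC)(CC)CC)C/C(C)=C/[C@@H](OCc2ccc(OC)cc2)[C@@H]1C#C
F8 | step 19 | (6S)-formate: C6-inverted formate ester of 23 | C=C(C)C(=O)O[C@@H]1C/C(CO[Si](c2ccccc2)(c2ccccc2)C(C)(C)C)=C\[C@@H](OC(C)=O)C/C(C)=C/[C@H](OC=O)[C@@H]1C(=C)B1OC(C)(C)C(C)(C)O1
F9 | step 19 | (6S)-alcohol: C6 epimer of 23 | C=C(C)C(=O)O[C@@H]1C/C(CO[Si](c2ccccc2)(c2ccccc2)C(C)(C)C)=C\[C@@H](OC(C)=O)C/C(C)=C/[C@H](O)[C@@H]1C(=C)B1OC(C)(C)C(C)(C)O1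
F10 | step 19 | (6S)-methanesulfonate of F9 | C=C(C)C(=O)O[C@@H]1C/C(CO[Si](c2ccccc2)(c2ccccc2)C(C)(C)C)=C\[C@@H](OC(C)=O)C/C(C)=C/[C@H](OS(C)(=O)=O)[C@@H]1C(=C)B1OC(C)(C)C(C)(C)O1
F11 | step 19 | caesium acrylate from F10 (CO2Cs in place of the boronate; not isolated) | C=C(C)C(=O)O[C@@H]1C/C(CO[Si](c2ccccc2)(c2ccccc2)C(C)(C)C)=C\[C@@H](OC(C)=O)C/C(C)=C/[C@H](OS(C)(=O)=O)[C@@H]1C(=C)C(=O)[O-].[Cs+]
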